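## Retrosynthetic overview

1. The nitrogen ring is cut at two bonds at once, N–C3 and C1–C8a. This leads back to a nitrogen-free (R)-1-arylpropan-2-ol and acetonitrile, which supplies N, C1 and the C1-methyl group. One flask covers triflation, invertive Ritter-type N-alkylation and nitrilium ring closure. A MOM ether on the naphthol oxygen is the only protecting group.
2. Enabling feature: in the benzenoid ring of the isoquinoline (C4a, C5, C6, C7, C8, C8a), the OMe groups at C6 and C8 flank the naphthyl-bearing C7. The open precursor ring is therefore locally C2-symmetric, with two equivalent free CH positions, each ortho to one OMe and para to the other (future C8a). The chain-bearing carbon (future C4a) is meta to both OMe groups and gives a phenonium ion no help.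
3. The biaryl bond (C7 to naphthalene C2) comes from a Suzuki–Miyaura coupling of a 2-naphthyl pinacol boronate with a 4-iodo-3,5-dimethoxyphenyl carbinol. The carbinol is made from 1-bromo-3,5-dimethoxybenzene and (R)-propylene oxide.
4. The naphthalene comes from an aryne annulation of a 3-alkoxybenzyne with lithiated N,N-diethyl-3-methylbut-2-enamide. This builds the methyl-bearing ring and places its oxygen peri to the protected one.
5. Ring order: both benzene rings are bought, the second naphthalene ring closes in step 3, and the nitrogen ring closes last in step 9.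

Key step: step 9

Assumption: the SMILES fixes only C3, which is S. The biaryl axis carries no descriptor, so no axial control is attempted and the product is taken as whatever rotamer or atropisomer mixture the axis adopts.

## Route

Step 1
Reactants: 1 3-bromophenol
Product: 2 1-bromo-3-(methoxymethoxy)benzene
Conditions: NaH, MOMCl, THF, 0 °C to rt
Reagents that add atoms: chloromethyl methyl ether (MOMCl), COCCl
Why: Williamson-type O-alkylation of the sodium phenoxide by the reactive α-chloro ether should give the MOM acetal, which is stable to the strong bases used later and directs the lithiations of steps 3 and 5.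

Step 2
Reactants: 3 3-methylbut-2-enoyl chloride
Product: 4 N,N-diethyl-3-methylbut-2-enamide
Conditions: Et2NH, aq NaOH, CH2Cl2, 0 °C
Reagents that add atoms: diethylamine, CCNCC
Why: Schotten–Baumann acylation of the secondary amine is fast at 0 °C and gives a tertiary amide that tolerates γ-deprotonation and later serves as the acyl donor.

Step 3
Reactants: 2 1-bromo-3-(methoxymethoxy)benzene; 4 N,N-diethyl-3-methylbut-2-enamide
Product: 8 8-(methoxymethoxy)-3-methylnaphthalen-1-ol, via lithium dienolate 5 (not isolated), via aryllithium 6 (not isolated), via aryne 7 (not isolated)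
Conditions: LiN(i-Pr)2 (3.3 equiv), THF, −78 °C to rt; aq NH4Cl
Reagents that add atoms: none
Why: In this anionic aryne annulation the base deprotonates 4 at the γ-methyl group cis to the carbonyl and 2 at the CH between Br and OMOM, LiBr loss on warming gives 7, the γ-carbon of 5 adds at the aryne carbon remote from the inductively withdrawing OMOM group, and the aryl anion next to OMOM acylates itself on the amide with loss of LiNEt2, so that tautomerisation should give the 1-naphthol with its oxygen peri to OMOM.

Step 4
Reactants: 8 8-(methoxymethoxy)-3-methylnaphthalen-1-ol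
Product: 9 1-methoxy-8-(methoxymethoxy)-3-methylnaphthalene
Conditions: MeI, K2CO3, DMF, rt
Reagents that add atoms: iodomethane, CI
Why: Williamson O-methylation of the naphtholate differentiates the two peri oxygens, the one in the methyl-bearing ring as OMe and the other as the removable MOM ether.

Step 5
Reactants: 9 1-methoxy-8-(methoxymethoxy)-3-methylnaphthalene
Product: 11 2-[8-methoxy-1-(methoxymethoxy)-6-methylnaphthalen-2-yl]-4,4,5,5-tetramethyl-1,3,2-dioxaborolane, via naphthyllithium 10 (not isolated)
Conditions: n-BuLi, TMEDA, THF, −78 to 0 °C; i-PrOBpin, −78 °C to rt; aq NH4Cl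
Reagents that add atoms: 2-isopropoxy-4,4,5,5-tetramethyl-1,3,2-dioxaborolane, CC(C)OB1OC(C)(C)C(C)(C)O1
Why: In this directed ortho-metalation the chelating OMOM group steers n-BuLi to its only ortho CH, the CH next to the weaker OMe director being shielded by the adjacent methyl group, and the aryllithium is borylated by addition to the borate ester and loss of isopropoxide.

Step 6
Reactants: 12 1-bromo-3,5-dimethoxybenzene; 13 (R)-propylene oxide
Product: 15 (2R)-1-(3,5-dimethoxyphenyl)propan-2-ol, via arylmagnesium bromide 14 (not isolated)
Conditions: Mg, THF, reflux; CuI (10 mol %), 13, −30 to 0 °C; aq NH4Cl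
Reagents that add atoms: none
Why: Copper-catalysed epoxide opening by the aryl Grignard reagent proceeds by SN2 attack at the unsubstituted CH2, so the stereocentre of 13 is untouched and is carried over as R.

Step 7
Reactants: 15 (2R)-1-(3,5-dimethoxyphenyl)propan-2-ol
Product: 17 (2R)-1-(4-iodo-3,5-dimethoxyphenyl)propan-2-ol, via dilithio species 16 (not isolated)
Conditions: n-BuLi (2.3 equiv), THF, 0 °C to rt; I2, −78 °C; aq Na2S2O3, aq NH4Cl
Reagents that add atoms: iodine, II
Why: In this directed ortho-metalation of the lithium alkoxide the second equivalent of n-BuLi removes the most acidic ring proton, the one between the two methoxy groups, as is usual for 5-alkylresorcinol dimethyl ethers, and iodine traps the aryllithium without touching the carbinol centre.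

Step 8
Reactants: 11 naphthyl pinacol boronate; 17 (2R)-1-(4-iodo-3,5-dimethoxyphenyl)propan-2-ol
Product: 18 (2R)-1-{3,5-dimethoxy-4-[8-methoxy-1-(methoxymethoxy)-6-methylnaphthalen-2-yl]phenyl}propan-2-ol
Conditions: Pd(OAc)2 (5 mol %), SPhos (10 mol %), K3PO4, toluene/H2O, 90 °C
Reagents that add atoms: none
Why: Suzuki–Miyaura coupling with the bulky, electron-rich biarylphosphine SPhos suits biaryls with three ortho substituents, tolerates the free alcohol and the MOM ether, and leaves the remote stereocentre alone.

Step 9
Reactants: 18 (2R)-1-{3,5-dimethoxy-4-[8-methoxy-1-(methoxymethoxy)-6-methylnaphthalen-2-yl]phenyl}propan-2-ol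
Product: 21 (3S)-6,8-dimethoxy-7-[8-methoxy-1-(methoxymethoxy)-6-methylnaphthalen-2-yl]-1,3-dimethyl-3,4-dihydroisoquinoline, via secondary triflate 19 (not isolated), via nitrilium triflate 20 (not isolated)
Conditions: Tf2O (1.05 equiv), 2,6-di-tert-butyl-4-methylpyridine (1.2 equiv), MeCN/CH2Cl2 1:1 (dilute), −40 °C to rt; aq NaHCO3
Reagents that add atoms: acetonitrile, CC#N
Why: Proposed new method: Tf2O turns the carbinol of 18 into the secondary triflate 19, acetonitrile as co-solvent displaces it from the rear (SN2, Ritter-type N-alkylation) to give the N-alkylnitrilium triflate 20, and the arene attacks the nitrilium carbon, after which loss of the ring proton should give 21 as its triflate salt, shielded by protonation from further alkylation. The closest known reaction types are the Tf2O-promoted tandem annulation of achiral 2-arylethanols with nitriles to 3,4-dihydroisoquinolines, the alkylation of nitriles by alkyl triflates to nitrilium salts, and the Bischler–Napieralski cyclisation, which passes through the same kind of nitrilium ion; what is new is the stereospecific use of an enantioenriched secondary carbinol. The only ring closed, the nitrogen ring, closes by 6-endo-dig electrophilic aromatic substitution that forms C1–C8a after the intermolecular N–C3 bond. C3 is the only stereocentre and is set as S by inversion of the R carbinol carbon derived from (R)-propylene oxide, and no bond to it is touched afterwards. Regioselectivity needs no control, because the two free ring positions are equivalent through the local C2 symmetry of the 3,5-dimethoxy-4-arylphenyl ring and each is activated by one ortho and one para methoxy group. The selectivity that must be won is direct displacement over phenonium participation, hydride shift and elimination, and it is secured by the ipso carbon lying meta to both methoxy groups, by the large excess of nitrile at low temperature, and by a pyridine base too hindered to attack carbon or to drive E2 loss of triflic acid.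

Step 10
Reactants: 21 MOM-protected dihydroisoquinoline
Product: 22 2-[(3S)-6,8-dimethoxy-1,3-dimethyl-3,4-dihydroisoquinolin-7-yl]-8-methoxy-6-methylnaphthalen-1-ol
Conditions: HCl, MeOH, 40 °C; aq NaHCO3
Reagents that add atoms: none
Why: Acid-catalysed acetal exchange with methanol (MOM cleavage) should free the naphthol while the imine is only protonated, the aryl methyl ethers are inert, and C3 keeps its configuration because imine–enamine tautomerism involves only the C1-methyl group.

## Compound list

1 | 3-bromophenol | Oc1cccc(Br)c1 | starting material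
2 | 1-bromo-3-(methoxymethoxy)benzene | COCOc1cccc(Br)c1 | intermediate
3 | 3-methylbut-2-enoyl chloride | CC(C)=CC(=O)Cl | starting material
4 | N,N-diethyl-3-methylbut-2-enamide | CCN(CC)C(=O)C=C(C)C | intermediate
5 | lithium dienolate of 4 | C=C(C)C=C(O[Li])N(CC)CC | intermediate
6 | [2-bromo-6-(methoxymethoxy)phenyl]lithium | COCOc1cccc(Br)c1[Li] | intermediate
7 | 3-(methoxymethoxy)benzyne | COCOC1=CC=CC#C1 | intermediate
8 | 8-(methoxymethoxy)-3-methylnaphthalen-1-ol | COCOc1cccc2cc(C)cc(O)c12 | intermediate
9 | 1-methoxy-8-(methoxymethoxy)-3-methylnaphthalene | COCOc1cccc2cc(C)cc(OC)c12 | intermediate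
10 | [8-methoxy-1-(methoxymethoxy)-6-methylnaphthalen-2-yl]lithium | COCOc1c([Li])ccc2cc(C)cc(OC)c12 | intermediate
11 | 2-[8-methoxy-1-(methoxymethoxy)-6-methylnaphthalen-2-yl]-4,4,5,5-tetramethyl-1,3,2-dioxaborolane | COCOc1c(B3OC(C)(C)C(C)(C)O3)ccc2cc(C)cc(OC)c12 | intermediate
12 | 1-bromo-3,5-dimethoxybenzene | COc1cc(Br)cc(OC)c1 | starting material
13 | (R)-propylene oxide | C[C@@H]1CO1 | starting material
14 | (3,5-dimethoxyphenyl)magnesium bromide | COc1cc(OC)cc([Mg]Br)c1 | intermediate
15 | (2R)-1-(3,5-dimethoxyphenyl)propan-2-ol | C[C@@H](O)Cc1cc(OC)cc(OC)c1 | intermediate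
16 | lithium (2R)-1-(4-lithio-3,5-dimethoxyphenyl)propan-2-olate | C[C@@H](O[Li])Cc1cc(OC)c([Li])c(OC)c1 | intermediate
17 | (2R)-1-(4-iodo-3,5-dimethoxyphenyl)propan-2-ol | C[C@@H](O)Cc1cc(OC)c(I)c(OC)c1 | intermediate
18 | (2R)-1-{3,5-dimethoxy-4-[8-methoxy-1-(methoxymethoxy)-6-methylnaphthalen-2-yl]phenyl}propan-2-ol | C[C@@H](O)Cc1cc(OC)c(c(OC)c1)-c1ccc2cc(C)cc(OC)c2c1OCOC | intermediate
19 | (2R)-1-{3,5-dimethoxy-4-[8-methoxy-1-(methoxymethoxy)-6-methylnaphthalen-2-yl]phenyl}propan-2-yl trifluoromethanesulfonate | C[C@@H](OS(=O)(=O)C(F)(F)F)Cc1cc(OC)c(c(OC)c1)-c1ccc2cc(C)cc(OC)c2c1OCOC | intermediate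
20 | N-[(2S)-1-{3,5-dimethoxy-4-[8-methoxy-1-(methoxymethoxy)-6-methylnaphthalen-2-yl]phenyl}propan-2-yl]acetonitrilium trifluoromethanesulfonate | C[C@H]([N+]#CC)Cc1cc(OC)c(c(OC)c1)-c1ccc2cc(C)cc(OC)c2c1OCOC.[O-]S(=O)(=O)C(F)(F)F | intermediate
21 | (3S)-6,8-dimethoxy-7-[8-methoxy-1-(methoxymethoxy)-6-methylnaphthalen-2-yl]-1,3-dimethyl-3,4-dihydroisoquinoline | COc1cc2c(c(OC)c1-c1ccc3cc(C)cc(OC)c3c1OCOC)C(C)=N[C@@H](C)C2 | intermediate
22 | 2-[(3S)-6,8-dimethoxy-1,3-dimethyl-3,4-dihydroisoquinolin-7-yl]-8-methoxy-6-methylnaphthalen-1-ol | COc1cc2c(c(OC)c1-c1ccc3cc(C)cc(OC)c3c1O)C(C)=N[C@@H](C)C2 | target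

## Step count and risks

Total steps: 10. Longest linear sequence: 7 steps (1, 3, 4, 5, 8, 9, 10).

**First risk, step 9.** The triflate may partly ionise, with aryl participation or hydride shift, which would erode the configurational purity at C3. It may also lose triflic acid to give the propenylarene before acetonitrile attacks.
- The fallback uses known chemistry, sets out from 18 and comes back at 21.
- Mitsunobu displacement of 18 with diphenylphosphoryl azide (PPh3, DIAD, THF) should give, with inversion, the (S)-azide F1.
- Staudinger reduction (PPh3, THF/H2O) gives the (S)-amine F2, and acetylation (Ac2O, Et3N, CH2Cl2) gives the (S)-acetamide F3.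
- A Bischler–Napieralski cyclisation by electrophilic amide activation (Tf2O, 2-chloropyridine, CH2Cl2, −78 °C to rt) then closes the same ring at the same equivalent positions to give 21.

**Second risk, step 3.** Diisopropylamine or the α-carbon of the dienolate may capture the aryne, and regiocontrol in the addition may be lost. Either would drain material before the ring closes.
- The fallback avoids the aryne altogether. It sets out from 2 and comes back at 8.
- Compound 2 is lithiated to aryllithium 6, which is held at −78 °C, below the temperature of LiBr loss.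
- Trapping 6 with 3-methylbut-2-enal gives the allylic alcohol F4, racemic at a centre that is erased in the next operation.
- Oxidation with MnO2 gives the aryl enone F5.
- A palladium-catalysed intramolecular γ-arylation of its dienolate (Pd(OAc)2, PPh3, Cs2CO3, DMF, 100 °C) joins the bromine-bearing carbon to the γ-methyl carbon, and tautomerisation gives 8.

**Third risk, step 8.** Protodeboronation of the ortho-alkoxy boronate may outrun the slow transmetalation onto the arylpalladium iodide that is crowded by two ortho methoxy groups.
- The fallback reverses the polarity of the partners under anhydrous Negishi conditions. It sets out from 9 and 15 and comes back at 18.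
- Naphthyllithium 10, made from 9 as in step 5, is quenched with I2 to give the naphthyl iodide F6.
- The dilithio species 16, made from 15 as in step 7, is transmetalated with ZnCl2 to give the arylzinc chloride F7.
- The two are coupled with Pd2(dba)3 and RuPhos in THF at 60 °C, and aqueous work-up gives 18.

## Further compounds

F1 | step 9 | 2-{4-[(2S)-2-azidopropyl]-2,6-dimethoxyphenyl}-8-methoxy-1-(methoxymethoxy)-6-methylnaphthalene | C[C@H](N=[N+]=[N-])Cc1cc(OC)c(c(OC)c1)-c1ccc2cc(C)cc(OC)c2c1OCOC
F2 | step 9 | (2S)-1-{3,5-dimethoxy-4-[8-methoxy-1-(methoxymethoxy)-6-methylnaphthalen-2-yl]phenyl}propan-2-amine | C[C@H](N)Cc1cc(OC)c(c(OC)c1)-c1ccc2cc(C)cc(OC)c2c1OCOC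
F3 | step 9 | N-[(2S)-1-{3,5-dimethoxy-4-[8-methoxy-1-(methoxymethoxy)-6-methylnaphthalen-2-yl]phenyl}propan-2-yl]acetamide | C[C@H](NC(C)=O)Cc1cc(OC)c(c(OC)c1)-c1ccc2cc(C)cc(OC)c2c1OCOC
F4 | step 3 | 1-[2-bromo-6-(methoxymethoxy)phenyl]-3-methylbut-2-en-1-ol (racemic) | CC(C)=CC(O)c1c(Br)cccc1OCOC
F5 | step 3 | 1-[2-bromo-6-(methoxymethoxy)phenyl]-3-methylbut-2-en-1-one | CC(C)=CC(=O)c1c(Br)cccc1OCOC
F6 | step 8 | 2-iodo-8-methoxy-1-(methoxymethoxy)-6-methylnaphthalene | COCOc1c(I)ccc2cc(C)cc(OC)c12
F7 | step 8 | lithium (2R)-1-[4-(chlorozincio)-3,5-dimethoxyphenyl]propan-2-olate | C[C@@H](O[Li])Cc1cc(OC)c([Zn]Cl)c(OC)c1
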